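**Retrosynthetic overview**

1. C1 is carried at the carboxyl level: target 17 ⇐ biaryl lactam 16 (LiAlH4); biaryl bond C5–C1' ⇐ Suzuki–Miyaura union of bromolactam 5 with naphthyl boronate 15.
2. Ring B (the N-heterocycle) ⇐ amide bond C1–N2, closed in the same pot in which an (S)-selective transaminase converts the C3 ketone of the achiral δ-keto ester 2 into the amine; N2, the C3 stereocentre and ring B arise in one operation.
3. Enabling feature: C3 (a carbon flanked by CH3 and by C4H2–aryl, i.e. a latent methyl ketone with one small and one large side) and C1 (on C8a) hang from the adjacent ring-A carbons C4a and C8a, so an amine born at C3 sits at six-ring distance from the C1 ester carbonyl.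
4. Keto ester 2 ⇐ lateral lithiation/acetylation of methyl 2,4-dimethoxy-6-methylbenzoate 1; naphthalene 15 ⇐ Stobbe annulation of 2-bromo-5-methoxybenzaldehyde 6, whose bromine blocks one ortho site and later serves as the coupling handle.
5. Ring order: ring A is bought; ring B in step 2; second naphthalene ring in step 5; the two halves are joined in step 11.

Key step: step 2

Assumption: the target SMILES defines only C3, which is (S); the hindered C5–C1' biaryl axis is undefined, so no axial control is planned and 16 and 17 are expected as atropisomer mixtures of the single (3S) series.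

**Route**

Step 1
Reactants: 1 methyl 2,4-dimethoxy-6-methylbenzoate
Product: 2 methyl 2,4-dimethoxy-6-(2-oxopropyl)benzoate
Conditions: LiN(iPr)2, THF, −78 °C; N-methoxy-N-methylacetamide, −78 to −40 °C; aq. NH4Cl
Reagents that add atoms: N-methoxy-N-methylacetamide, CC(=O)N(C)OC
Why: Lateral lithiation of the ortho-toluate gives the ester-stabilised benzylic anion, which is acylated by the Weinreb amide, whose stable tetrahedral chelate should prevent over-addition and product enolisation until the quench.

Step 2
Reactants: 2 methyl 2,4-dimethoxy-6-(2-oxopropyl)benzoate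
Product: 4 (3S)-6,8-dimethoxy-3-methyl-3,4-dihydroisoquinolin-1(2H)-one, via amino ester 3 (not isolated)
Conditions: (S)-selective ω-transaminase (Chromobacterium violaceum enzyme), pyridoxal 5'-phosphate (cat.), iPrNH2 (1 M), KH2PO4/K2HPO4 buffer pH 8.0, DMSO (10 vol%), 30 °C; then pH 10, 45 °C
Reagents that add atoms: isopropylamine, CC(C)N
Why: The enzyme-bound pyridoxamine (charged from isopropylamine, which leaves as acetone) condenses with the C3 ketone of 2, the ketimine is tautomerised through the quinonoid intermediate and protonated at C3 by the active-site lysine, and hydrolysis releases amino ester 3, whose nitrogen then adds to the C1 ester carbonyl and expels methanol to form the C1–N2 amide bond. The closest known reaction type is the transaminase amination of gamma- and delta-keto esters (and the regioselective monoamination of diketones) followed by spontaneous cyclisation to lactams or cyclic imines. Ring B closes by a 6-exo-trig acyl substitution, made easy because C3 and C1 are held on the adjacent ring-A carbons C4a and C8a. The only new stereocentre, C3, is set by the enzyme: the methyl group sits in the small pocket and the arylmethyl group in the large pocket, which for an (S)-selective transaminase should give the (S)-amine, the same sense as for 1-arylpropan-2-amines. The step needs chemoselectivity for the ketone over the ester (esters are not transaminase substrates), freedom from enol lactonisation to the isocoumarin (secured by pH 8 and 30 °C) and a favourable equilibrium (secured by excess isopropylamine and by the irreversible lactam closure that removes 3). C3 is not alpha to a carbonyl group, so it cannot epimerise later.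

Step 3
Reactants: 4 (3S)-6,8-dimethoxy-3-methyl-3,4-dihydroisoquinolin-1(2H)-one
Product: 5 (3S)-5-bromo-6,8-dimethoxy-3-methyl-3,4-dihydroisoquinolin-1(2H)-one
Conditions: N-bromosuccinimide, MeCN, 0 to 25 °C, dark
Reagents that add atoms: N-bromosuccinimide, O=C1CCC(=O)N1Br
Why: Electrophilic aromatic bromination should go to C5, which is para to the C8 methoxy and ortho to the C6 methoxy group, rather than to C7, which is flanked by two methoxy groups.

Step 4
Reactants: 6 2-bromo-5-methoxybenzaldehyde; 7 dimethyl succinate
Product: 8 (3E)-4-(2-bromo-5-methoxyphenyl)-3-(methoxycarbonyl)but-3-enoic acid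
Conditions: NaOMe, MeOH, reflux; then aq. HCl
Reagents that add atoms: none
Why: Stobbe condensation (aldol addition, lactonisation to the paraconate, base-induced ring opening) gives the alkylidene succinic half-ester, the (E)-isomer with the aryl group cis to the CH2CO2H arm being favoured.

Step 5
Reactants: 8 (3E)-4-(2-bromo-5-methoxyphenyl)-3-(methoxycarbonyl)but-3-enoic acid
Product: 9 methyl 4-acetoxy-8-bromo-5-methoxynaphthalene-2-carboxylate
Conditions: Ac2O, NaOAc, 140 °C
Reagents that add atoms: acetic anhydride, CC(=O)OC(C)=O
Why: The mixed anhydride undergoes intramolecular Friedel–Crafts acylation at the only free ortho position (the other is blocked by bromine, the open one is activated by the ortho methoxy group), and the resulting naphthol is acetylated in situ.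

Step 6
Reactants: 9 methyl 4-acetoxy-8-bromo-5-methoxynaphthalene-2-carboxylate
Product: 11 methyl 8-bromo-4,5-dimethoxynaphthalene-2-carboxylate, via naphthol 10 (not isolated)
Conditions: K2CO3, MeOH, 25 °C; then evaporate, MeI, K2CO3, DMF, 40 °C
Reagents that add atoms: iodomethane, CI
Why: Methanolysis of the aryl acetate (the methyl ester is unchanged in methanol) followed by Williamson O-methylation of the naphtholate.

Step 7
Reactants: 11 methyl 8-bromo-4,5-dimethoxynaphthalene-2-carboxylate
Product: 12 (8-bromo-4,5-dimethoxynaphthalen-2-yl)methanol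
Conditions: LiAlH4, THF, 0 °C
Reagents that add atoms: none
Why: Hydride reduction of the ester to the primary alcohol, under which the aryl bromide should be inert at 0 °C.

Step 8
Reactants: 12 (8-bromo-4,5-dimethoxynaphthalen-2-yl)methanol
Product: 13 1-bromo-7-(bromomethyl)-4,5-dimethoxynaphthalene
Conditions: CBr4, PPh3, CH2Cl2, 0 °C
Reagents that add atoms: carbon tetrabromide, BrC(Br)(Br)Br
Why: Appel reaction, a neutral conversion of the primary benzylic alcohol into the bromide.

Step 9
Reactants: 13 1-bromo-7-(bromomethyl)-4,5-dimethoxynaphthalene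
Product: 14 1-bromo-4,5-dimethoxy-7-methylnaphthalene
Conditions: LiBHEt3, THF, 0 °C
Reagents that add atoms: none
Why: SN2 hydride displacement of the benzylic bromide, which is far faster than any reaction of the aryl bromide with the borohydride at 0 °C.

Step 10
Reactants: 14 1-bromo-4,5-dimethoxy-7-methylnaphthalene
Product: 15 2-(4,5-dimethoxy-7-methylnaphthalen-1-yl)-4,4,5,5-tetramethyl-1,3,2-dioxaborolane
Conditions: bis(pinacolato)diboron, Pd(dppf)Cl2 (cat.), KOAc, 1,4-dioxane, 90 °C
Reagents that add atoms: bis(pinacolato)diboron, CC1(C)OB(OC1(C)C)B1OC(C)(C)C(C)(C)O1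
Why: Miyaura borylation of the aryl bromide, with acetate as the mild base that avoids homocoupling.

Step 11
Reactants: 5 (3S)-5-bromo-6,8-dimethoxy-3-methyl-3,4-dihydroisoquinolin-1(2H)-one; 15 2-(4,5-dimethoxy-7-methylnaphthalen-1-yl)-4,4,5,5-tetramethyl-1,3,2-dioxaborolane
Product: 16 (3S)-5-(4,5-dimethoxy-7-methylnaphthalen-1-yl)-6,8-dimethoxy-3-methyl-3,4-dihydroisoquinolin-1(2H)-one
Conditions: Pd(OAc)2 (cat.), SPhos, K3PO4, toluene/H2O, 100 °C
Reagents that add atoms: none
Why: Suzuki–Miyaura coupling with a dialkylbiarylphosphine ligand, which is suited to electron-rich, ortho,ortho'-flanked bromides and tolerates the lactam N–H; C3 is untouched.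

Step 12
Reactants: 16 (3S)-5-(4,5-dimethoxy-7-methylnaphthalen-1-yl)-6,8-dimethoxy-3-methyl-3,4-dihydroisoquinolin-1(2H)-one
Product: 17 (3S)-5-(4,5-dimethoxy-7-methylnaphthalen-1-yl)-6,8-dimethoxy-3-methyl-1,2,3,4-tetrahydroisoquinoline
Conditions: LiAlH4, THF, reflux; aq. NaOH work-up
Reagents that add atoms: none
Why: LiAlH4 reduction of the secondary lactam through the hemiaminal aluminate and the cyclic imine turns C1 into CH2, while the aryl methyl ethers and the biaryl are inert and the C3 centre is not epimerisable.

**Compound list**

1 | methyl 2,4-dimethoxy-6-methylbenzoate | COC(=O)c1c(C)cc(OC)cc1OC | starting material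
2 | methyl 2,4-dimethoxy-6-(2-oxopropyl)benzoate | COC(=O)c1c(CC(C)=O)cc(OC)cc1OC | intermediate
3 | methyl 2-[(2S)-2-aminopropyl]-4,6-dimethoxybenzoate | COC(=O)c1c(C[C@H](C)N)cc(OC)cc1OC | intermediate
4 | (3S)-6,8-dimethoxy-3-methyl-3,4-dihydroisoquinolin-1(2H)-one | COc1cc(OC)cc2c1C(=O)N[C@@H](C)C2 | intermediate
5 | (3S)-5-bromo-6,8-dimethoxy-3-methyl-3,4-dihydroisoquinolin-1(2H)-one | COc1cc(OC)c(Br)c2c1C(=O)N[C@@H](C)C2 | intermediate
6 | 2-bromo-5-methoxybenzaldehyde | COc1ccc(Br)c(C=O)c1 | starting material
7 | dimethyl succinate | COC(=O)CCC(=O)OC | starting material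
8 | (3E)-4-(2-bromo-5-methoxyphenyl)-3-(methoxycarbonyl)but-3-enoic acid | COc1ccc(Br)c(/C=C(\CC(=O)O)C(=O)OC)c1 | intermediate
9 | methyl 4-acetoxy-8-bromo-5-methoxynaphthalene-2-carboxylate | COC(=O)c1cc(OC(C)=O)c2c(OC)ccc(Br)c2c1 | intermediate
10 | methyl 8-bromo-4-hydroxy-5-methoxynaphthalene-2-carboxylate | COC(=O)c1cc(O)c2c(OC)ccc(Br)c2c1 | intermediate
11 | methyl 8-bromo-4,5-dimethoxynaphthalene-2-carboxylate | COC(=O)c1cc(OC)c2c(OC)ccc(Br)c2c1 | intermediate
12 | (8-bromo-4,5-dimethoxynaphthalen-2-yl)methanol | OCc1cc(OC)c2c(OC)ccc(Br)c2c1 | intermediate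
13 | 1-bromo-7-(bromomethyl)-4,5-dimethoxynaphthalene | BrCc1cc(OC)c2c(OC)ccc(Br)c2c1 | intermediate
14 | 1-bromo-4,5-dimethoxy-7-methylnaphthalene | Cc1cc(OC)c2c(OC)ccc(Br)c2c1 | intermediate
15 | 2-(4,5-dimethoxy-7-methylnaphthalen-1-yl)-4,4,5,5-tetramethyl-1,3,2-dioxaborolane | Cc1cc(OC)c2c(OC)ccc(B3OC(C)(C)C(C)(C)O3)c2c1 | intermediate
16 | (3S)-5-(4,5-dimethoxy-7-methylnaphthalen-1-yl)-6,8-dimethoxy-3-methyl-3,4-dihydroisoquinolin-1(2H)-one | COc1cc(OC)c(-c2ccc(OC)c3c(OC)cc(C)cc23)c2c1C(=O)N[C@@H](C)C2 | intermediate
17 | (3S)-5-(4,5-dimethoxy-7-methylnaphthalen-1-yl)-6,8-dimethoxy-3-methyl-1,2,3,4-tetrahydroisoquinoline | COc1cc(OC)c(-c2ccc(OC)c3c(OC)cc(C)cc23)c2c1CN[C@@H](C)C2 | target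

**Step count and risks**

Total step count: 12. Longest linear sequence: 9 steps (steps 4 to 12).

Steps most likely to fail:

Step 2. The doubly substituted arylacetone may bind poorly in the enzyme's large pocket, giving slow turnover, or the electron-rich, ortho-flanked benzoate may undergo lactam closure only sluggishly. The fallback sets out from 2 and uses a chiral-auxiliary reductive amination: condensation with (S)-1-phenylethylamine (Ti(OiPr)4, THF) and hydrogenation over PtO2 in EtOH should favour the like-configured amine, which is purified from its diastereomer as methyl 2,4-dimethoxy-6-[(2S)-2-{[(1S)-1-phenylethyl]amino}propyl]benzoate F1. Hydrogenolysis of the benzylic N-substituent (H2, Pd(OH)2 on carbon, MeOH) should give amino ester 3, and warming with K2CO3 in MeOH closes the lactam, so the fallback comes back to the route at 4.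

Step 11. Oxidative addition and transmetalation at the doubly ortho-flanked, electron-rich bromide may be slow, with protodeboronation of the electron-rich naphthyl boronate competing. The fallback sets out from 14 (with 5) and changes to a Negishi union: bromine–lithium exchange on 14 (nBuLi, THF, −78 °C) and transmetalation with ZnCl2 give (4,5-dimethoxy-7-methylnaphthalen-1-yl)zinc chloride F2, which is used in excess and coupled with 5 under Pd(PtBu3)2 catalysis in THF/NMP at 60 °C. The organozinc cannot protodeboronate and transmetalates faster; the fallback comes back to the route at 16.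

Step 12. Hydride delivery to the C1 carbonyl, which is deactivated by the two methoxy groups and flanked by the C8 methoxy group, may stall at unreacted lactam or at the hemiaminal stage. The fallback sets out from 16 and activates the amide first: O-ethylation with Et3OBF4 in CH2Cl2 at 25 °C gives the lactim ether (3S)-5-(4,5-dimethoxy-7-methylnaphthalen-1-yl)-1-ethoxy-6,8-dimethoxy-3-methyl-3,4-dihydroisoquinoline F3. NaBH4 in EtOH (0 to 25 °C) should then reduce it, with loss of ethanol, through the cyclic imine to the amine, so the fallback comes back to the route at 17.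

**Further compounds**

F1 | step 2 | methyl 2,4-dimethoxy-6-[(2S)-2-{[(1S)-1-phenylethyl]amino}propyl]benzoate | COC(=O)c1c(C[C@H](C)N[C@@H](C)c2ccccc2)cc(OC)cc1OC
F2 | step 11 | (4,5-dimethoxy-7-methylnaphthalen-1-yl)zinc chloride | Cc1cc(OC)c2c(OC)ccc([Zn]Cl)c2c1
F3 | step 12 | (3S)-5-(4,5-dimethoxy-7-methylnaphthalen-1-yl)-1-ethoxy-6,8-dimethoxy-3-methyl-3,4-dihydroisoquinoline | COc1cc(OC)c(-c2ccc(OC)c3c(OC)cc(C)cc23)c2c1C(OCC)=N[C@@H](C)C2
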